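**Plan**
- Retrosynthetic cuts: (a) the O–Si bond. (b) The C=CH2 and C–CH3 bonds of the inner isopropenyl group, back to a lactone C=O held on O6. (c) Together, the side-chain CH2–CH bond and the O6–C(=O) bond, a formal [4+2] that splits the molecule into an o-quinone methide and a C7 acyl unit. (d) C5–CH2 (Mannich), O1–C2 (epoxide opening), the aryl–prenyl bond and the aryl–C(=O) bond (Friedel–Crafts).
- Enabling feature: on the benzofuran benzene ring the free 6-OH is ortho to C5–CH2, so O6–C6–C5–CH2 is a latent 1-oxadiene (o-quinone methide). It is pushed by 4-OMe and O1 and pulled by the 7-aroyl group. O4 is methylated and O1 is in the ring, so only one quinone methide can form.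
- Forward order: benzophenone, then C-prenylation of the C2-symmetric 2,6-dihydroxy-4-methoxy ring, then the dihydrofuran ring, then the CH2–NMe3+ handle. The key annulation then closes a temporary δ-lactone ring, the lactone is opened and its carbonyl turned into the isopropenyl group, and the silyl ether is removed.
- Stereochemistry: C2 (S) comes from a Shi epoxidation, which gives the (R)-epoxide, followed by invertive 5-exo opening. The side-chain CH (R) comes from the chiral triazolium carbene catalyst in the key step.

Key step: step 12

Remark on numbering: benzofuran numbering is used throughout. O1, C2 (hydroxyisopropyl), C3, C3a, C4 (OMe), C5 (side chain), C6 (OH), C7 (aroyl), C7a. The 3′ position is the oxygenated position of the benzoyl ring.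
Assumption: the sense of induction of the triazolium catalyst is assigned by analogy with related azolium-enolate annulations. Both antipodes are commercial, and the one that delivers (R) at the new centre is meant.

**Step 1**
Reactants: 1 3-acetoxybenzoic acid; 2 1,3,5-trimethoxybenzene
Product: 4 3-(2,4,6-trimethoxybenzoyl)phenyl acetate, via mixed aroyl trifluoroacetate 3 (not isolated)
Conditions: (CF3CO)2O (1.5 equiv), CH2Cl2, rt, 1 h; then 2, 0 °C → rt
Reagents that add atoms: none
Why: Friedel–Crafts acylation via the mixed aroyl trifluoroacetate should proceed without a metal Lewis acid because 2 is strongly activated and has only one kind of C–H, the ketone formed deactivates the ring against a second acylation, and the aryl acetate is inert to TFAA/TFA.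

**Step 2**
Reactants: 4 3-(2,4,6-trimethoxybenzoyl)phenyl acetate
Product: 6 (2,6-dihydroxy-4-methoxyphenyl)(3-hydroxyphenyl)methanone, via bis-demethylated acetate 5 (not isolated)
Conditions: BCl3 (6 equiv), CH2Cl2, −78 °C → rt; then MeOH, 50 °C
Reagents that add atoms: none
Why: Chelation-directed aryl methyl ether cleavage: boron bound to the ketone oxygen should remove only the two ortho methyl groups and spare the para one, and the HCl/MeOH generated on quenching transesterifies the aryl acetate, so the C2-symmetric 2,6-dihydroxy-4-methoxy pattern is reached in one operation.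

**Step 3**
Reactants: 6 (2,6-dihydroxy-4-methoxyphenyl)(3-hydroxyphenyl)methanone
Product: 7 (2,6-dihydroxy-4-methoxyphenyl){3-[(triisopropylsilyl)oxy]phenyl}methanone
Conditions: TIPSCl (1.05 equiv), imidazole, DMF, 0 °C
Reagents that add atoms: triisopropylsilyl chloride CC(C)[Si](Cl)(C(C)C)C(C)C
Why: Sterically controlled silylation: the bulky chlorosilane should take the unhindered 3′-OH, whereas the 2- and 6-OH are hydrogen-bonded to the ketone and flanked by the aroyl group.

**Step 4**
Reactants: 7 (2,6-dihydroxy-4-methoxyphenyl){3-[(triisopropylsilyl)oxy]phenyl}methanone; 8 prenyl bromide (1-bromo-3-methylbut-2-ene)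
Product: 9 [2,6-dihydroxy-4-methoxy-3-(3-methylbut-2-en-1-yl)phenyl]{3-[(triisopropylsilyl)oxy]phenyl}methanone
Conditions: 8 (1.0 equiv), DBU (1.1 equiv), THF, 0 °C → rt
Reagents that add atoms: none
Why: C-alkylation of the ambident acylphloroglucinol-type phenoxide with an allylic bromide; C3 and C5 are equivalent in 7, so mono-C-prenylation can give only one constitution, and one equivalent of halide limits double alkylation.

**Step 5**
Reactants: 9 the 3-prenyl-2,6-dihydroxy benzophenone
Product: 10 bis(tert-butyl carbonate) of 9 (both ring-A phenols as O-Boc)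
Conditions: Boc2O (2.5 equiv), DMAP (10 mol %), MeCN, rt
Reagents that add atoms: di-tert-butyl dicarbonate CC(C)(C)OC(=O)OC(=O)OC(C)(C)C
Why: DMAP-catalysed O-tert-butoxycarbonylation masks both oxidation-prone phenols for the epoxidation with a group that is stable to cold pH 10 buffer and can later be removed by mild base without touching the TIPS ether.

**Step 6**
Reactants: 10 bis(tert-butyl carbonate) of 9
Product: 11 the (R)-epoxide of 10, side chain [(2R)-3,3-dimethyloxiran-2-yl]methyl
Conditions: D-fructose-derived Shi ketone (30 mol %), Oxone, K2CO3, Na2B4O7/Na2EDTA buffer, Bu4NHSO4 (cat.), MeCN–dimethoxymethane–H2O, 0 °C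
Reagents that add atoms: Oxone (potassium peroxymonosulfate) [K+].[O-]S(=O)(=O)OO
Why: Shi asymmetric epoxidation: the dioxirane of the D-fructose-derived ketone should transfer oxygen to the only alkene, a trisubstituted one, through the spiro transition state and give the (R)-epoxide, this being the source of the dihydrofuran stereocentre.

**Step 7**
Reactants: 11 the (R)-epoxide
Product: 13 [(2S)-6-hydroxy-2-(2-hydroxypropan-2-yl)-4-methoxy-2,3-dihydro-1-benzofuran-7-yl]{3-[(triisopropylsilyl)oxy]phenyl}methanone, via epoxy bisphenol 12 (not isolated)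
Conditions: K2CO3, MeOH, 0 °C → rt
Reagents that add atoms: none
Why: Base methanolysis of the aryl carbonates frees the phenoxides, and the one next to the side chain (its other neighbour is OMe) should open the epoxide at the secondary carbon by 5-exo-tet SN2 attack with inversion, (R) to (S), basic conditions disfavouring the 6-endo chromanol.

**Step 8**
Reactants: 13 the (2S)-dihydrobenzofuran
Product: 14 the 5-[(dimethylamino)methyl] derivative of 13 (Mannich base)
Conditions: aq CH2O, aq Me2NH, EtOH, rt
Reagents that add atoms: formaldehyde C=O; dimethylamine CNC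
Why: Phenol Mannich aminomethylation: C5 is the only free position of the electron-rich ring and lies ortho to the free 6-OH, while the acyl-deactivated silyloxyphenyl ring does not compete.

**Step 9**
Reactants: 14 the Mannich base
Product: 15 the (benzofuran-5-yl)methyl-trimethylammonium iodide
Conditions: MeI (5 equiv), Et2O–CH2Cl2, rt, dark; filtration
Reagents that add atoms: iodomethane CI
Why: Menshutkin quaternisation turns the amine into a leaving group; without added base the phenol and the tertiary alcohol are not methylated, and the salt should precipitate and be collected by filtration.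

**Step 10**
Reactants: 16 5-oxohexanoic acid
Product: 17 5-methylhex-5-enoic acid
Conditions: Ph3PCH3Br (2.2 equiv), KOtBu (3.3 equiv), THF, 0 °C → rt; then aq HCl
Reagents that add atoms: methyltriphenylphosphonium bromide C[P+](c1ccccc1)(c1ccccc1)c1ccccc1.[Br-]
Why: Wittig methylenation of the ketone in the presence of the carboxylate, which is inert to the ylide once deprotonated by the extra base.

**Step 11**
Reactants: 17 5-methylhex-5-enoic acid
Product: 18 1-(1H-imidazol-1-yl)-5-methylhex-5-en-1-one
Conditions: CDI (1.1 equiv), CH2Cl2, rt; brief aqueous wash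
Reagents that add atoms: 1,1′-carbonyldiimidazole O=C(n1ccnc1)n1ccnc1
Why: Carboxyl activation with CDI gives the N-acylimidazole, the acyl donor needed to load the carbene catalyst, with only gaseous and water-soluble co-products.

**Step 12**
Reactants: 15 the trimethylammonium iodide; 18 1-(1H-imidazol-1-yl)-5-methylhex-5-en-1-one
Product: 20 (2S,6R)-2-(2-hydroxypropan-2-yl)-4-methoxy-6-(3-methylbut-3-en-1-yl)-9-{3-[(triisopropylsilyl)oxy]benzoyl}-2,3,5,6-tetrahydro-7H-furo[3,2-g]chromen-7-one, via o-quinone methide 19 (not isolated)
Conditions: aminoindanol-derived N-mesityl triazolium tetrafluoroborate (single enantiomer, 15 mol %), iPr2NEt (1.3 equiv), 18 (1.5 equiv), 4 Å MS, THF, −20 → 0 °C, 15 added in portions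
Reagents that add atoms: none
Why: Deprotonation of the 6-OH of 15 expels NMe3 (1,4-elimination) to give o-quinone methide 19, while the carbene is acylated by 18 and the acyl azolium is deprotonated to a (Z)-azolium enolate; the enolate α-carbon adds to the exocyclic CH2 of 19 (rearomatising Michael addition, the new CH2–CH bond) and the liberated C6 phenoxide is acylated by the acyl azolium, which releases the carbene. The closest known reaction type is the carbene-catalysed enantioselective formal [4+2] annulation of acylimidazole-derived azolium enolates with in situ generated, methylene-unsubstituted o-quinone methides to 3-substituted 3,4-dihydrocoumarins. The one ring closed, the temporary δ-lactone, forms by 6-exo-trig attack of O6 on the acyl azolium carbonyl, overall an inverse-demand oxa-[4+2] across O=C6–C5=CH2. The new stereocentre (R) is set by the catalyst, whose indane wall shields one face of the enolate so that 19 is met on the Si face of the α-carbon, and the distant (S)-centre of the dihydrofuran plays no part. Regiochemistry needs no control because only one quinone methide can form, and C- over heteroatom capture rests on the reversibility of NMe3 and imidazole addition, on the TIPS cap at O3′ and on the inertness of the tertiary alcohol. Slow dissolution of the sparingly soluble salt 15 keeps 19 dilute and should suppress its dimerisation.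

**Step 13**
Reactants: 20 the lactone
Product: 21 (2R)-2-{[benzofuran-5-yl]methyl}-N-methoxy-N,5-dimethylhex-5-enamide (Weinreb amide with free 6-OH; benzofuran unit as in 13)
Conditions: MeNH(OMe)·HCl, AlMe3, CH2Cl2, 0 °C → rt; aq HCl work-up
Reagents that add atoms: N,O-dimethylhydroxylamine hydrochloride CNOC.Cl
Why: Weinreb aminolysis with the aluminium amide should open the activated aryl lactone irreversibly under weakly basic conditions, so that the α-stereocentre is kept, the 6-OH is released and the ketone, TIPS ether and alkene are untouched.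

**Step 14**
Reactants: 21 the Weinreb amide
Product: 22 (3R)-3-{[benzofuran-5-yl]methyl}-6-methylhept-6-en-2-one (methyl ketone; benzofuran unit as in 13)
Conditions: MeMgBr (3.5 equiv), THF, −78 → −20 °C; aq NH4Cl
Reagents that add atoms: methylmagnesium bromide C[Mg]Br
Why: Weinreb ketone synthesis: the chelated tetrahedral intermediate stops the addition at the ketone stage, and at low temperature the diaryl ketone should not compete because it is flanked by two ortho oxygens and, as the magnesium phenoxide, is a vinylogous carboxylate.

**Step 15**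
Reactants: 22 the methyl ketone
Product: 23 the 3′-O-TIPS ether of the target
Conditions: Ph3PCH3Br (3.2 equiv), KHMDS (3.0 equiv), THF, −78 → 0 °C
Reagents that add atoms: methyltriphenylphosphonium bromide C[P+](c1ccccc1)(c1ccccc1)c1ccccc1.[Br-]
Why: Wittig methylenation of the unhindered methyl ketone with the non-stabilised ylide at low temperature, where addition should outrun enolisation so that the adjacent stereocentre is retained, the first equivalent of ylide converting the phenol into a phenoxide that further deactivates the hindered diaryl ketone.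

**Step 16**
Reactants: 23 the 3′-O-TIPS ether of the target
Product: 24 [(2S)-6-hydroxy-2-(2-hydroxypropan-2-yl)-4-methoxy-5-[(2R)-5-methyl-2-(prop-1-en-2-yl)hex-5-en-1-yl]-2,3-dihydro-1-benzofuran-7-yl](3-hydroxyphenyl)methanone (target)
Conditions: TBAF, AcOH (1:1), THF, 0 °C
Reagents that add atoms: none
Why: Fluoride-induced cleavage of the aryl silyl ether, buffered with acetic acid, leaves the two 1,1-disubstituted alkenes, the tertiary alcohol and both stereocentres untouched and avoids the acid that would cyclise the 6-OH onto the isopropenyl group.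

**Compound list**
1 | 3-acetoxybenzoic acid | CC(=O)Oc1cccc(C(=O)O)c1 | starting material
2 | 1,3,5-trimethoxybenzene | COc1cc(OC)cc(OC)c1 | starting material
3 | 3-acetoxybenzoic trifluoroacetic anhydride (not isolated) | CC(=O)Oc1cccc(C(=O)OC(=O)C(F)(F)F)c1 | intermediate
4 | 3-(2,4,6-trimethoxybenzoyl)phenyl acetate | CC(=O)Oc1cccc(C(=O)c2c(OC)cc(OC)cc2OC)c1 | intermediate
5 | 3-(2,6-dihydroxy-4-methoxybenzoyl)phenyl acetate (not isolated) | CC(=O)Oc1cccc(C(=O)c2c(O)cc(OC)cc2O)c1 | intermediate
6 | (2,6-dihydroxy-4-methoxyphenyl)(3-hydroxyphenyl)methanone | COc1cc(O)c(C(=O)c2cccc(O)c2)c(O)c1 | intermediate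
7 | (2,6-dihydroxy-4-methoxyphenyl){3-[(triisopropylsilyl)oxy]phenyl}methanone | COc1cc(O)c(C(=O)c2cccc(O[Si](C(C)C)(C(C)C)C(C)C)c2)c(O)c1 | intermediate
8 | prenyl bromide | CC(C)=CCBr | starting material
9 | [2,6-dihydroxy-4-methoxy-3-(3-methylbut-2-en-1-yl)phenyl]{3-[(triisopropylsilyl)oxy]phenyl}methanone | COc1cc(O)c(C(=O)c2cccc(O[Si](C(C)C)(C(C)C)C(C)C)c2)c(O)c1CC=C(C)C | intermediate
10 | bis(tert-butyl carbonate) of 9 | COc1cc(OC(=O)OC(C)(C)C)c(C(=O)c2cccc(O[Si](C(C)C)(C(C)C)C(C)C)c2)c(OC(=O)OC(C)(C)C)c1CC=C(C)C | intermediate
11 | (R)-epoxide of 10 | COc1cc(OC(=O)OC(C)(C)C)c(C(=O)c2cccc(O[Si](C(C)C)(C(C)C)C(C)C)c2)c(OC(=O)OC(C)(C)C)c1C[C@H]1OC1(C)C | intermediate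
12 | (R)-epoxy bisphenol (not isolated) | COc1cc(O)c(C(=O)c2cccc(O[Si](C(C)C)(C(C)C)C(C)C)c2)c(O)c1C[C@H]1OC1(C)C | intermediate
13 | [(2S)-6-hydroxy-2-(2-hydroxypropan-2-yl)-4-methoxy-2,3-dihydro-1-benzofuran-7-yl]{3-[(triisopropylsilyl)oxy]phenyl}methanone | COc1cc(O)c(C(=O)c2cccc(O[Si](C(C)C)(C(C)C)C(C)C)c2)c2c1C[C@@H](C(C)(C)O)O2 | intermediate
14 | 5-[(dimethylamino)methyl] derivative of 13 | CN(C)Cc1c(O)c(C(=O)c2cccc(O[Si](C(C)C)(C(C)C)C(C)C)c2)c2c(c1OC)C[C@@H](C(C)(C)O)O2 | intermediate
15 | trimethylammonium iodide from 14 | C[N+](C)(C)Cc1c(O)c(C(=O)c2cccc(O[Si](C(C)C)(C(C)C)C(C)C)c2)c2c(c1OC)C[C@@H](C(C)(C)O)O2.[I-] | intermediate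
16 | 5-oxohexanoic acid | CC(=O)CCCC(=O)O | starting material
17 | 5-methylhex-5-enoic acid | C=C(C)CCCC(=O)O | intermediate
18 | 1-(1H-imidazol-1-yl)-5-methylhex-5-en-1-one | C=C(C)CCCC(=O)n1ccnc1 | intermediate
19 | (2S)-5-methylidene-6-oxo o-quinone methide of the benzofuran (not isolated) | C=C1C(=O)C(C(=O)c2cccc(O[Si](C(C)C)(C(C)C)C(C)C)c2)=C2O[C@H](C(C)(C)O)CC2=C1OC | intermediate
20 | (2S,6R)-tetrahydrofuro[3,2-g]chromen-7-one lactone | C=C(C)CC[C@@H]1Cc2c(OC)c3C[C@@H](C(C)(C)O)Oc3c(C(=O)c4cccc(O[Si](C(C)C)(C(C)C)C(C)C)c4)c2OC1=O | intermediate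
21 | (2R)-Weinreb amide | C=C(C)CC[C@H](Cc1c(O)c(C(=O)c2cccc(O[Si](C(C)C)(C(C)C)C(C)C)c2)c2c(c1OC)C[C@@H](C(C)(C)O)O2)C(=O)N(C)OC | intermediate
22 | (3R)-methyl ketone | C=C(C)CC[C@H](Cc1c(O)c(C(=O)c2cccc(O[Si](C(C)C)(C(C)C)C(C)C)c2)c2c(c1OC)C[C@@H](C(C)(C)O)O2)C(C)=O | intermediate
23 | 3′-O-TIPS ether of the target | C=C(C)CC[C@H](Cc1c(O)c(C(=O)c2cccc(O[Si](C(C)C)(C(C)C)C(C)C)c2)c2c(c1OC)C[C@@H](C(C)(C)O)O2)C(=C)C | intermediate
24 | CNP0263422.2 | C=C(C)CC[C@H](Cc1c(O)c(C(=O)c2cccc(O)c2)c2c(c1OC)C[C@@H](C(C)(C)O)O2)C(=C)C | target

Total step count: 16. Longest linear sequence: 14 (steps 1–9 and 12–16).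

**Steps most likely to fail**

Step 12.
- What may go wrong: self-condensation of the quinone methide may outrun its capture by the catalyst-bound enolate. Ring closure by the weakly nucleophilic, ketone-chelated phenoxide may be sluggish and stall turnover. Facial discrimination may be insufficient, or base may erode the new centre in the activated aryl lactone.
- Fallback (auxiliary control with a stoichiometric nucleophile instead of catalyst control): acid 17 is coupled through its pivalic mixed anhydride with lithiated (S)-4-benzyloxazolidin-2-one to give (S)-4-benzyl-3-(5-methylhex-5-enoyl)oxazolidin-2-one F1.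
- The sodium (Z)-enolate of F1 (NaHMDS, THF, −78 °C, two equivalents, one serving as base) is treated with salt 15. Quinone methide 19 is then released in the presence of the chiral enolate and is attacked on the face away from the benzyl group, giving the imide adduct F2.
- On warming with catalytic DBU the C6 phenoxide displaces the auxiliary, and the route is rejoined at lactone 20.

Step 14.
- What may go wrong: the Grignard reagent may also add to the diaryl ketone, or the amide may be consumed incompletely at the low temperature needed for selectivity.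
- Fallback (palladium-catalysed acyl cross-coupling instead of polar addition): it sets out from lactone 20, which is opened with Me2AlSEt (AlMe3, EtSH, CH2Cl2, 0 °C) to the S-ethyl thioester F3.
- Fukuyama coupling of F3 with MeZnI and PdCl2(PPh3)2 in THF–toluene, a reagent pair that does not touch ketones, gives methyl ketone 22. Amide 21 is bypassed.

Step 4.
- What may go wrong: O-alkylation and double or geminal alkylation may compete with mono C-alkylation.
- Fallback (sigmatropic delivery instead of direct C-alkylation): it sets out from 7, which is O-alkylated once with isobutyl 2-methylbut-3-en-2-yl carbonate under Pd(PPh3)4 catalysis (THF, 0 °C) to the 1,1-dimethylallyl aryl ether F4.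
- On heating in toluene F4 undergoes an aromatic Claisen rearrangement. The only free ortho position is C3, and allyl inversion delivers the normal prenyl group, so the route is rejoined at 9.

**Further compounds**
F1 | step 12 | (S)-4-benzyl-3-(5-methylhex-5-enoyl)oxazolidin-2-one | C=C(C)CCCC(=O)N1C(=O)OC[C@@H]1Cc1ccccc1
F2 | step 12 | (4S)-4-benzyl-3-[(2R)-2-{[benzofuran-5-yl]methyl}-5-methylhex-5-enoyl]oxazolidin-2-one (imide adduct, benzofuran unit as in 13) | C=C(C)CC[C@H](Cc1c(O)c(C(=O)c2cccc(O[Si](C(C)C)(C(C)C)C(C)C)c2)c2c(c1OC)C[C@@H](C(C)(C)O)O2)C(=O)N1C(=O)OC[C@@H]1Cc1ccccc1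
F3 | step 14 | S-ethyl (2R)-2-{[benzofuran-5-yl]methyl}-5-methylhex-5-enethioate (benzofuran unit as in 13) | C=C(C)CC[C@H](Cc1c(O)c(C(=O)c2cccc(O[Si](C(C)C)(C(C)C)C(C)C)c2)c2c(c1OC)C[C@@H](C(C)(C)O)O2)C(=O)SCC
F4 | step 4 | {2-hydroxy-4-methoxy-6-[(2-methylbut-3-en-2-yl)oxy]phenyl}{3-[(triisopropylsilyl)oxy]phenyl}methanone | C=CC(C)(C)Oc1cc(OC)cc(O)c1C(=O)c1cccc(O[Si](C(C)C)(C(C)C)C(C)C)c1
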